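| setting | birch | maple | cedar | flask |
|---|---|---|---|---|
| substrate | 0.55 M | 0.83 M | 1.1 M | 1.1 M |
| coupling partner | 2.2 M | 2.2 M | 2.2 M | 2.20 M |
| other conformer | 0.11 M | 0.11 M | 0.17 M | 0.110 M |
| remark | run made earlier | run made earlier | run made earlier |  |
| time |  |  |  | 80 min |

| run | time / min | target / % | isomer of the product / % |
|---|---|---|---|
| birch | 5.00 | 24.3 | 17.7 |
| birch | 15.0 | 44.7 | 18.5 |
| birch | 25.0 | 55.0 | 18.3 |
| birch | 40.0 | 64.1 | 18.9 |
| birch | 60.0 | 71.1 | 19.3 |
| birch | 80.0 | 75.0 | 20.7 |
| birch | 90.0 | 76.4 | 19.9 |
| maple | 15.0 | 45.3 | 13.9 |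
| maple | 30.0 | 59.6 | 14.0 |
| maple | 40.0 | 65.2 | 14.3 |
| maple | 60.0 | 72.7 | 15.3 |
| maple | 80.0 | 77.4 | 15.8 |
| maple | 90.0 | 79.3 | 16.0 |
| cedar | 8.00 | 31.2 | 13.9 |
| cedar | 25.0 | 51.3 | 15.1 |
| cedar | 40.0 | 60.6 | 17.1 |
| cedar | 60.0 | 67.8 | 17.0 |
| cedar | 90.0 | 74.0 | 17.8 |

(readings scatter by 0.3 percentage points)



1. ratio of target to isomer of the product at 2.0 s
2. ratio of target to isomer of the product at 1.5 min
3. ratio of target to isomer of the product at 80 min

Start from 9.09%: this is the flask's head start, c(other conformer) over c(substrate) + c(other conformer) at the charge. In cedar the head start is 13.4% and the first isomer reading 13.9%; in birch they are 16.7% and 17.7%. So you can treat isomer as the head start plus a small correction. From first reading to last, averaged over birch, maple and cedar, isomer gains 0.0650 per unit of target, an inverse selectivity factor.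

Now turn the question round. For isomer to equal target in the flask, on this reckoning, target must stand at 9.72%. Cedar, with the flask's substrate and partner charges but more other conformer, read 74.0% of target at 90.0 min, more than that mark; take that reading as a rough stand-in for the flask at 80 min and the reckoning gives a ratio of 5.32. Cedar's chord to 8.00 min gives 5.85% of target at 1.5 min, but that chord is steeper than the next one, so the readings bend and I hold the resulting 0.644 for the flask at 1.5 min as a low estimate. The earliest reading of the runs comes at 5.00 min, so I give no figure for 2.0 s.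

The forecast says 0.1, 1.05 and 5.6, holding that “the other conformer goes quickly and essentially wholly to isomer”. Its late ratio stands above mine.

The flask gives 0.143, 1.15 and 5.68; the forecast's first is low by a factor of 1.43, and its other two hold within tolerance. In the flask, target passes isomer at 1.27 min. At 80.0 min the flask's isomer is 13.5%, the head start plus 4.4 percentage points, which over 77.0% of target is 0.0573 per unit.

    coupling partner ⇌ dormant form (K = 1.40, k = 0.00160 s⁻¹)
    coupling partner + other conformer → isomer of the product (k = 0.0570 M⁻¹ s⁻¹)
    substrate + coupling partner → target (k = 7.20 × 10⁻⁴ M⁻¹ s⁻¹)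
    substrate ⇌ other conformer (K = 0.0170, k = 3.50 × 10⁻⁵ s⁻¹)

A neighbouring flask charged with 2.8 M of substrate has a head start of 3.78%; hold target at the flask's percentage and scale by the head starts, and the ratio at 1.5 min comes to 2.77. The computed neighbour gives 2.67.

The data are simulated for an exercise, noise included.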